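**Strategy.** The dihydrofuran ring is cut at C3–C3a and O1–C7a. These two bonds sit on neighbouring carbons of ring A beside the C7 methoxy group, which are the ortho C–H and ipso C–I positions of a 2-iodoanisole. A single palladium/norbornene annulation of methyl 3-(4-iodo-3-methoxyphenyl)propanoate with an enantiopure cis-epoxide should make both bonds, close the five-membered ring and convert the cis-epoxide into the trans-2,3 pattern (inversion at C3, retention at C2). The epoxide carries ring C as a pivalate-masked syringyl group and the C3 hydroxymethyl as a silyl ether, bought in with the alkyne so that no separate silylation is needed. Two deprotections finish the synthesis.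

Key step: step 8

Assumption: the (R,R)-manganese salen catalyst is taken to deliver oxygen to 9 in the facial sense known for cis-β-methylstyrene (benzylic carbon R), otherwise its enantiomer is used; palladium-bound species inside the catalytic cycle of step 8 do not accumulate and are described in words, not numbered.

**Step 1**
Reactants: 1 4-bromo-3-methoxybenzaldehyde
Product: 2 methyl (E)-3-(4-bromo-3-methoxyphenyl)prop-2-enoate
Conditions: Ph3P=CHCO2Me (1.2 equiv), toluene, 80 °C
Reagents that add atoms: methyl (triphenylphosphoranylidene)acetate, COC(=O)C=P(c1ccccc1)(c1ccccc1)c1ccccc1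
Why: Wittig olefination with a stabilised ylide should give the cinnamate cleanly, and its E/Z outcome is of no consequence because the double bond is saturated in step 2.

**Step 2**
Reactants: 2 methyl (E)-3-(4-bromo-3-methoxyphenyl)prop-2-enoate
Product: 3 methyl 3-(4-bromo-3-methoxyphenyl)propanoate
Conditions: H2 (4 bar), RhCl(PPh3)3 (3 mol%), THF/MeOH 1:1, 40 °C
Reagents that add atoms: none
Why: Homogeneous catalytic hydrogenation with the rhodium–phosphine complex should saturate the conjugated alkene without hydrogenolysis of the C–Br bond or reduction of the ester.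

**Step 3**
Reactants: 3 methyl 3-(4-bromo-3-methoxyphenyl)propanoate
Product: 4 methyl 3-(4-iodo-3-methoxyphenyl)propanoate
Conditions: NaI (2 equiv), CuI (10 mol%), trans-N,N'-dimethylcyclohexane-1,2-diamine (20 mol%), 1,4-dioxane, 110 °C
Reagents that add atoms: sodium iodide, [Na+].[I-]
Why: The copper-catalysed aromatic Finkelstein exchange, driven by the poor solubility of NaBr in dioxane, should give the iodide needed for fast oxidative addition in step 8 while the ester stays inert.

**Step 4**
Reactants: 5 4-bromo-2,6-dimethoxyphenol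
Product: 6 4-bromo-2,6-dimethoxyphenyl 2,2-dimethylpropanoate (pivalate)
Conditions: PivCl (1.3 equiv), Et3N, DMAP (cat.), CH2Cl2, 0 °C → rt
Reagents that add atoms: pivaloyl chloride, CC(C)(C)C(=O)Cl
Why: DMAP-catalysed O-acylation of the phenol should give a pivalate that makes ring C electron-poor and withstands the amine, hypochlorite buffer and carbonate of the later steps.

**Step 5**
Reactants: 6 4-bromo-2,6-dimethoxyphenyl 2,2-dimethylpropanoate; 7 tert-butyldimethyl(prop-2-yn-1-yloxy)silane
Product: 8 4-[3-(tert-butyldimethylsilyloxy)prop-1-yn-1-yl]-2,6-dimethoxyphenyl 2,2-dimethylpropanoate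
Conditions: PdCl2(PhCN)2 (3 mol%), [HP(t-Bu)3]BF4 (6 mol%), CuI (2 mol%), i-Pr2NH, 1,4-dioxane, rt → 40 °C
Reagents that add atoms: none
Why: Sonogashira coupling should proceed near room temperature because the bromide sits para to the acyloxy group and the phosphine is bulky and electron-rich, the hindered amine leaves the pivalate alone, and using the alkyne already as its silyl ether saves a protection step.

**Step 6**
Reactants: 8 4-[3-(tert-butyldimethylsilyloxy)prop-1-yn-1-yl]-2,6-dimethoxyphenyl 2,2-dimethylpropanoate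
Product: 9 4-[(Z)-3-(tert-butyldimethylsilyloxy)prop-1-en-1-yl]-2,6-dimethoxyphenyl 2,2-dimethylpropanoate
Conditions: H2 (1 atm), Pd/CaCO3 poisoned with Pb(OAc)2 (Lindlar catalyst), quinoline, EtOAc, rt
Reagents that add atoms: none
Why: Lindlar semihydrogenation adds H2 to one face of the alkyne on the poisoned palladium surface and should stop at the (Z)-alkene, with quinoline suppressing over-reduction and isomerisation.

**Step 7**
Reactants: 9 4-[(Z)-3-(tert-butyldimethylsilyloxy)prop-1-en-1-yl]-2,6-dimethoxyphenyl 2,2-dimethylpropanoate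
Product: 10 4-[(2R,3S)-3-(tert-butyldimethylsilyloxymethyl)oxiran-2-yl]-2,6-dimethoxyphenyl 2,2-dimethylpropanoate (cis-epoxide)
Conditions: (R,R)-(salen)MnCl [salen = N,N'-bis(3,5-di-tert-butylsalicylidene)cyclohexane-1,2-diaminate; trivalent manganese] (5 mol%), 4-phenylpyridine N-oxide (20 mol%), aq. NaOCl (pH 11.3, Na2HPO4), CH2Cl2, 0 °C
Reagents that add atoms: sodium hypochlorite, [Na+].[O-]Cl
Why: In the Jacobsen–Katsuki epoxidation the oxo-manganese salen species transfers oxygen side-on to one enantioface of the conjugated cis-alkene, so the (R,R)-ligand should set both epoxide carbons at once as (2R,3S) with the cis geometry kept, and the low temperature with the N-oxide additive limits leakage to the trans-epoxide.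

**Step 8**
Reactants: 4 methyl 3-(4-iodo-3-methoxyphenyl)propanoate; 10 4-[(2R,3S)-3-(tert-butyldimethylsilyloxymethyl)oxiran-2-yl]-2,6-dimethoxyphenyl 2,2-dimethylpropanoate
Product: 11 methyl 3-[(2S,3R)-3-(tert-butyldimethylsilyloxymethyl)-2-(3,5-dimethoxy-4-pivaloyloxyphenyl)-7-methoxy-2,3-dihydro-1-benzofuran-5-yl]propanoate
Conditions: Pd(OAc)2 (10 mol%), 2-dicyclohexylphosphino-2',6'-diisopropoxybiphenyl (20 mol%), isopropyl norborn-5-ene-2-carboxylate (50 mol%), Cs2CO3 (1.5 equiv), 10 (1.5 equiv), NMP, 100 °C, Ar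
Reagents that add atoms: none
Why: Proposed new method: zerovalent palladium (from Pd(OAc)2 and the phosphine) inserts into the C–I bond of 4, the norbornene ester inserts and the C3a–H bond is palladated to give the five-membered aryl–norbornyl palladacycle of divalent palladium, which attacks C3 of 10 in an SN2 manner anti to the C3–O bond to give an alkyl alkoxide complex of tetravalent palladium; reductive elimination makes C3–C3a, β-carbon elimination expels the norbornene, and the tethered C2 alkoxide then couples with the ipso carbon. The closest known reaction type is the palladium/norbornene annulation of ortho-substituted aryl iodides with terminal epoxides to 2-substituted 2,3-dihydrobenzofurans, whereas opening an internal aryl epoxide at its non-benzylic carbon has no precedent in this manifold. The dihydrofuran ring closes by C(aryl)–O reductive elimination from a six-membered oxapalladacycle, a formal [3+2] annulation across the ortho and ipso carbons of ring A. C3 is set by stereospecific inversion of the (S)-configured epoxide carbon and C2 is carried over with its C–O bond intact, so the cis-epoxide should map onto the (2S,3R)-trans ring. The step needs attack at C3 and not at benzylic C2: the para-pivaloyloxy group makes ring C electron-poor and disfavours ionisation or metal insertion at C2–O, the silyl ether neither chelates nor acts as a good β-leaving group on the palladium-bound C3, and the C7 methoxy group blocks the second ortho position so that only one alkylation can occur. Regioselectivity at the epoxide remains the unproven point of the route.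

**Step 9**
Reactants: 11 methyl 3-[(2S,3R)-3-(tert-butyldimethylsilyloxymethyl)-2-(3,5-dimethoxy-4-pivaloyloxyphenyl)-7-methoxy-2,3-dihydro-1-benzofuran-5-yl]propanoate
Product: 12 methyl 3-[(2S,3R)-2-(3,5-dimethoxy-4-pivaloyloxyphenyl)-3-(hydroxymethyl)-7-methoxy-2,3-dihydro-1-benzofuran-5-yl]propanoate
Conditions: TBAF (1.2 equiv), AcOH (1.2 equiv), THF, 0 °C → rt
Reagents that add atoms: none
Why: Fluoride-mediated silyl ether cleavage is driven by the strong Si–F bond, and acetic acid buffering keeps the medium non-basic so that the aryl pivalate and the methyl ester stay intact.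

**Step 10**
Reactants: 12 methyl 3-[(2S,3R)-2-(3,5-dimethoxy-4-pivaloyloxyphenyl)-3-(hydroxymethyl)-7-methoxy-2,3-dihydro-1-benzofuran-5-yl]propanoate
Product: 13 methyl 3-[(2S,3R)-2-(4-hydroxy-3,5-dimethoxyphenyl)-3-(hydroxymethyl)-7-methoxy-2,3-dihydro-1-benzofuran-5-yl]propanoate (target)
Conditions: K2CO3 (0.5 equiv), MeOH, rt → 40 °C, Ar; aq. NH4Cl work-up
Reagents that add atoms: none
Why: Base-catalysed transesterification with methanol should cleave the aryl ester through its phenoxide leaving group while exchange at the methyl ester is degenerate in methanol, and neither stereocentre is touched at this temperature.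

**Compound list**
1 | 4-bromo-3-methoxybenzaldehyde | COc1cc(C=O)ccc1Br | starting material
2 | methyl (E)-3-(4-bromo-3-methoxyphenyl)prop-2-enoate | COC(=O)/C=C/c1ccc(Br)c(OC)c1 | intermediate
3 | methyl 3-(4-bromo-3-methoxyphenyl)propanoate | COC(=O)CCc1ccc(Br)c(OC)c1 | intermediate
4 | methyl 3-(4-iodo-3-methoxyphenyl)propanoate | COC(=O)CCc1ccc(I)c(OC)c1 | intermediate
5 | 4-bromo-2,6-dimethoxyphenol | COc1cc(Br)cc(OC)c1O | starting material
6 | 4-bromo-2,6-dimethoxyphenyl 2,2-dimethylpropanoate | COc1cc(Br)cc(OC)c1OC(=O)C(C)(C)C | intermediate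
7 | tert-butyldimethyl(prop-2-yn-1-yloxy)silane | C#CCO[Si](C)(C)C(C)(C)C | starting material
8 | 4-[3-(tert-butyldimethylsilyloxy)prop-1-yn-1-yl]-2,6-dimethoxyphenyl 2,2-dimethylpropanoate | CC(C)(C)[Si](C)(C)OCC#Cc1cc(OC)c(OC(=O)C(C)(C)C)c(OC)c1 | intermediate
9 | 4-[(Z)-3-(tert-butyldimethylsilyloxy)prop-1-en-1-yl]-2,6-dimethoxyphenyl 2,2-dimethylpropanoate | CC(C)(C)[Si](C)(C)OC/C=C\c1cc(OC)c(OC(=O)C(C)(C)C)c(OC)c1 | intermediate
10 | 4-[(2R,3S)-3-(tert-butyldimethylsilyloxymethyl)oxiran-2-yl]-2,6-dimethoxyphenyl 2,2-dimethylpropanoate | CC(C)(C)[Si](C)(C)OC[C@@H]1O[C@@H]1c1cc(OC)c(OC(=O)C(C)(C)C)c(OC)c1 | intermediate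
11 | methyl 3-[(2S,3R)-3-(tert-butyldimethylsilyloxymethyl)-2-(3,5-dimethoxy-4-pivaloyloxyphenyl)-7-methoxy-2,3-dihydro-1-benzofuran-5-yl]propanoate | COC(=O)CCc1cc(OC)c2c(c1)[C@H](CO[Si](C)(C)C(C)(C)C)[C@@H](c1cc(OC)c(OC(=O)C(C)(C)C)c(OC)c1)O2 | intermediate
12 | methyl 3-[(2S,3R)-2-(3,5-dimethoxy-4-pivaloyloxyphenyl)-3-(hydroxymethyl)-7-methoxy-2,3-dihydro-1-benzofuran-5-yl]propanoate | COC(=O)CCc1cc(OC)c2c(c1)[C@H](CO)[C@@H](c1cc(OC)c(OC(=O)C(C)(C)C)c(OC)c1)O2 | intermediate
13 | methyl 3-[(2S,3R)-2-(4-hydroxy-3,5-dimethoxyphenyl)-3-(hydroxymethyl)-7-methoxy-2,3-dihydro-1-benzofuran-5-yl]propanoate (CNP0362206.1) | COC(=O)CCc1cc(OC)c2c(c1)[C@H](CO)[C@@H](c1cc(OC)c(O)c(OC)c1)O2 | target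

**Totals**
Total step count: 10. Longest linear sequence: 7 steps (steps 4–10, from 5 to 13).

**Steps most likely to fail**

1. Step 8. The palladacycle may open the epoxide at benzylic C2 instead of C3, palladium may isomerise the epoxide to a carbonyl compound, or the internal epoxide may not react at all. The fallback makes the two bonds in separate, known operations, O1–C2 first. It sets out from aryl bromide 6 and rejoins the route at 12.
   - Suzuki–Miyaura coupling of 6 with purchased (E)-tert-butyldimethyl{[3-(4,4,5,5-tetramethyl-1,3,2-dioxaborolan-2-yl)prop-2-en-1-yl]oxy}silane (CC(C)(C)[Si](C)(C)OC/C=C/B1OC(C)(C)C(C)(C)O1; PdCl2(dppf), K3PO4, dioxane/H2O, 80 °C) would give 4-[(E)-3-(tert-butyldimethylsilyloxy)prop-1-en-1-yl]-2,6-dimethoxyphenyl 2,2-dimethylpropanoate F1.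
   - TBAF/AcOH would free 4-[(E)-3-hydroxyprop-1-en-1-yl]-2,6-dimethoxyphenyl 2,2-dimethylpropanoate F2, and ClCO2Me/pyridine would convert it into (E)-3-(3,5-dimethoxy-4-pivaloyloxyphenyl)prop-2-en-1-yl methyl carbonate F3.
   - Ring A would come from purchased methyl 3-(4-hydroxy-3-methoxyphenyl)propanoate (COC(=O)CCc1ccc(O)c(OC)c1), iodinated ortho to the hydroxyl (I2, KI, aq. NaHCO3) to methyl 3-(4-hydroxy-3-iodo-5-methoxyphenyl)propanoate F4.
   - Iridium-catalysed asymmetric allylic etherification of F3 with the lithium phenoxide of F4 ([Ir(cod)Cl]2, chiral phosphoramidite ligand of the enantiomer giving the S ether, THF, 50 °C) should give the branched ether methyl 3-[4-({(1S)-1-(3,5-dimethoxy-4-pivaloyloxyphenyl)prop-2-en-1-yl}oxy)-3-iodo-5-methoxyphenyl]propanoate F5, which fixes C2.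
   - A 5-exo-trig aryl radical cyclisation with nitroxyl trapping (Bu3SnH, TEMPO, benzene, 70 °C) should then form C3–C3a anti to the C2 aryl group and give the alkoxyamine methyl 3-[(2S,3R)-2-(3,5-dimethoxy-4-pivaloyloxyphenyl)-7-methoxy-3-{[(2,2,6,6-tetramethylpiperidin-1-yl)oxy]methyl}-2,3-dihydro-1-benzofuran-5-yl]propanoate F6.
   - Zn/AcOH would cleave the N–O bond of F6 and deliver 12.

2. Step 7. The stepwise oxygen transfer to a conjugated cis-alkene may erode enantioselectivity and leak to the trans-epoxide, and the aryl epoxide may open under acid during isolation. The fallback replaces the manganese-oxo transfer by a hydroxyl-directed, concerted epoxidation that cannot scramble the alkene geometry. It sets out from 9 and returns at 10.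
   - TBAF/AcOH would give 4-[(Z)-3-hydroxyprop-1-en-1-yl]-2,6-dimethoxyphenyl 2,2-dimethylpropanoate F7.
   - Katsuki–Sharpless epoxidation (Ti(OiPr)4, L-(+)-diisopropyl tartrate, t-BuOOH, 4 Å molecular sieves, CH2Cl2, −20 °C) should give 4-[(2R,3S)-3-(hydroxymethyl)oxiran-2-yl]-2,6-dimethoxyphenyl 2,2-dimethylpropanoate F8. By the empirical face-selection rule the L-tartrate places S configuration at the epoxide carbon bearing the hydroxymethyl group.
   - TBSCl/imidazole in DMF would return 10.

3. Step 10. Methanolysis of the doubly ortho-substituted, hindered aryl pivalate may be incomplete under conditions mild enough to spare the methyl ester, and forcing with base risks ring opening at C2 through a quinone methide. The fallback stops protecting the methyl ester. It sets out from 12 and returns at 13.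
   - LiOH (THF/H2O, rt, Ar) would hydrolyse both the pivalate and the methyl ester to 3-[(2S,3R)-2-(4-hydroxy-3,5-dimethoxyphenyl)-3-(hydroxymethyl)-7-methoxy-2,3-dihydro-1-benzofuran-5-yl]propanoic acid F9.
   - Carboxylate-selective alkylation (MeI, KHCO3, DMF, rt; bicarbonate does not deprotonate the phenol) would give 13.

**Further compounds**
F1 | step 8 | 4-[(E)-3-(tert-butyldimethylsilyloxy)prop-1-en-1-yl]-2,6-dimethoxyphenyl 2,2-dimethylpropanoate | CC(C)(C)[Si](C)(C)OC/C=C/c1cc(OC)c(OC(=O)C(C)(C)C)c(OC)c1
F2 | step 8 | 4-[(E)-3-hydroxyprop-1-en-1-yl]-2,6-dimethoxyphenyl 2,2-dimethylpropanoate | OC/C=C/c1cc(OC)c(OC(=O)C(C)(C)C)c(OC)c1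
F3 | step 8 | (E)-3-(3,5-dimethoxy-4-pivaloyloxyphenyl)prop-2-en-1-yl methyl carbonate | COC(=O)OC/C=C/c1cc(OC)c(OC(=O)C(C)(C)C)c(OC)c1
F4 | step 8 | methyl 3-(4-hydroxy-3-iodo-5-methoxyphenyl)propanoate | COC(=O)CCc1cc(I)c(O)c(OC)c1
F5 | step 8 | methyl 3-[4-({(1S)-1-(3,5-dimethoxy-4-pivaloyloxyphenyl)prop-2-en-1-yl}oxy)-3-iodo-5-methoxyphenyl]propanoate | COC(=O)CCc1cc(I)c(O[C@@H](C=C)c2cc(OC)c(OC(=O)C(C)(C)C)c(OC)c2)c(OC)c1
F6 | step 8 | methyl 3-[(2S,3R)-2-(3,5-dimethoxy-4-pivaloyloxyphenyl)-7-methoxy-3-{[(2,2,6,6-tetramethylpiperidin-1-yl)oxy]methyl}-2,3-dihydro-1-benzofuran-5-yl]propanoate | COC(=O)CCc1cc(OC)c2c(c1)[C@H](CON1C(C)(C)CCCC1(C)C)[C@@H](c1cc(OC)c(OC(=O)C(C)(C)C)c(OC)c1)O2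
F7 | step 7 | 4-[(Z)-3-hydroxyprop-1-en-1-yl]-2,6-dimethoxyphenyl 2,2-dimethylpropanoate | OC/C=C\c1cc(OC)c(OC(=O)C(C)(C)C)c(OC)c1
F8 | step 7 | 4-[(2R,3S)-3-(hydroxymethyl)oxiran-2-yl]-2,6-dimethoxyphenyl 2,2-dimethylpropanoate | OC[C@@H]1O[C@@H]1c1cc(OC)c(OC(=O)C(C)(C)C)c(OC)c1
F9 | step 10 | 3-[(2S,3R)-2-(4-hydroxy-3,5-dimethoxyphenyl)-3-(hydroxymethyl)-7-methoxy-2,3-dihydro-1-benzofuran-5-yl]propanoic acid | OC(=O)CCc1cc(OC)c2c(c1)[C@H](CO)[C@@H](c1cc(OC)c(O)c(OC)c1)O2
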